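## The problem

Target 13, 4-[(2R,3R)-7-allyl-5-methoxy-3-methyl-2,3-dihydro-1,4-benzodioxin-2-yl]-2,6-dimethoxyphenol, is a 1,4-benzodioxane neolignan. Its catechol-derived ring A (methoxyl on C5, allyl on C7) is bridged through O1 and O4 by the unit C2–C3, with a 4-hydroxy-3,5-dimethoxyphenyl ring (ring C) on C2 and a methyl group on C3. The first difficulty is regiochemical: O4, next to the C5 methoxyl, must be bound to C3 and O1 to the benzylic C2, yet the two oxygens of a 3-methoxy-5-allylcatechol are too alike to be alkylated one at a time with confidence. The second is stereochemical: C2 and C3 are both R, which places aryl and methyl trans on the dioxane ring (ring B). The two centres are adjacent, so one of them, once fixed, can direct the other by 1,2-induction in an open-chain carbonyl addition. Whatever closes ring B must then leave both centres alone, which argues against forming the C2–O1 bond late, because a benzylic carbon para to an oxygenated ring ionises easily. Three groups limit the reagents: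
- the allyl chain: no hydrogenation, and a risk of bromine addition and of base-induced migration to the propenyl isomer;
- the ring C phenol: it needs a mask that comes off without acid or hydrogen;
- the C2–O1 benzylic ether: acid-labile, and base-labile through a quinone methide once the para phenol is free.

The feature that opens the problem is that O4 on C4a lies para to the C7 allyl group and ortho to the C5 methoxyl, exactly as the hydroxyl of eugenol does. A eugenol ether therefore already holds ring A with O4 in place and lacks only the aryl C8a–O1 bond. In such an ether C8a–H lies between O4 and C8, so a bromine on C8 makes it the most acidic ring hydrogen and gives access to an aryne between C8 and C8a, which a tethered C2 alkoxide can reach only at C8a.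

## Retrosynthesis

**13 ⇒ 12 (O–Si bond on ring C).** The phenol of 13 is masked as the triisopropylsilyl ether 12. A silyl ether is removed by fluoride, which spares the allyl group and the benzylic ether; a benzyl ether would need hydrogen and an acetal would need acid. The bulkier triisopropylsilyl group is preferred to a smaller silyl group because it must outlast a lithium alkoxide and a lithium amide in the preceding step.

**12 ⇒ 9 (aryl C8a–O1 bond, ring B).** Cutting the aryl C8a–O1 bond leads to the open-chain bromo alcohol 9, an ether of 5-bromoeugenol in which both stereocentres are already present. The neighbouring cuts are weaker: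
- the aryl C4a–O4 cut brings back the catechol differentiation problem;
- the alkyl C2–O1 cut would make the ionisable benzylic bond at the end;
- the alkyl C3–O4 cut needs an SN2 closure at a secondary carbon flanked by that same benzylic centre.

In the forward direction a hindered lithium amide must remove C8a–H of 9 and expel bromide to give aryne 10. The tethered alkoxide must add to C8a to give aryllithium 11, which is protonated to 12. No bond to C2 or C3 is touched.

**9 ⇒ 5 + 8 (C2–aryl bond; 8 ⇐ 7 ⇐ 6).** Cutting the bond between C2 and ring C gives the α-aryloxy aldehyde 5 and the arylmagnesium bromide 8. Reagent 8 is made from the silyl ether 7 of commercial 4-bromo-2,6-dimethoxyphenol 6. This cut is preferred to reduction of a ketone because it builds the carbon skeleton and the C2 centre in one operation. The 2-methoxyphenoxy group on C3 offers two oxygens for chelation of magnesium, so the existing C3 centre should steer the aryl group to the threo (1R,2R) alcohol. The forward reaction has to be run so that chelation, not the Felkin–Anh mode, decides the face.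

**5 ⇒ 4 ⇒ 3 (oxidation level; C8–Br bond).** Aldehyde 5 is the partial reduction product of ester 4, and 4 is the ring bromide of ester 3. Bromine is introduced at the ester stage, before ring C is present, because ring C would compete for the electrophile. In 3 the only free position para to an alkoxy group is the one para to methoxyl and ortho to allyl, which is C8 of the target. The forward bromination must attack the ring and not the terminal alkene.

**3 ⇒ 1 + 2 (C3–O4 bond).** The C3–O4 bond is formed from eugenol 1 and ethyl (S)-lactate 2 by Mitsunobu etherification with inversion. The cheap natural lactate thus delivers the (R) configuration required at C3, and eugenol supplies ring A with the allyl group, the methoxyl and O4 in their final positions.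

## Roads not taken

**Alternative 1:** The cut is the aryl C4a–O4 bond. The secondary C3 alkoxide of bromo benzoate A1, formed with KN(SiMe3)2, would displace bromide from C4a para to the ester to give benzodioxane ester A2.
- Merits: ring A comes from a benzoate whose two oxygen positions are equivalent by symmetry until one is methylated, so the regiochemistry of the catechol is never in question. No aryne and no strong amide base meet an allyl group, because the allyl group is not yet there. In these two respects this road is cleaner than the chosen one.
- Weak points: the bromide sits between two alkoxy donors and is activated by a single para ester only, a poor substrate for nucleophilic aromatic substitution, so forcing conditions would be needed. The benzylic C2–O1 ether of A1 has to be made stereoselectively beforehand at a carbon prone to ionisation. After ring closure the ester must still be turned into the allyl group (reduction, activation, vinyl coupling), and the methoxymethyl group must be removed with acid next to the acid-labile C2–O1 bond.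
- Comparison: the chosen plan carries the allyl group from the first step, sets both centres before the ring is closed and is about four steps shorter. It pays with the need to control a strong base in the presence of the allyl group.

**Alternative 2:** The cuts are O1–C2 and C2–C3. A rhodium carbene, formed from aryldiazomethane A4 with a chiral dirhodium tetracarboxylate such as Rh2(S-DOSP)4, would add to O1 of the benzodioxole acetal A3. A 1,2-shift of the acetal carbon from oxygen to the carbene carbon would then expand the five-membered acetal to the dioxane A5.
- Merits: this is the most convergent road. Two bonds, ring B and both stereocentres are made in one catalytic step, from an acetal that fixes the ring A regiochemistry and without a chiral-pool reagent. On paper it is shorter than the chosen route.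
- Weak points: the carbene must choose O1 over O4, which differ only by the neighbouring methoxyl. The 1,2-shift of an oxonium ylide runs through a radical or ion pair that transmits little of the catalyst's chirality, so neither the trans relationship nor the absolute configuration is assured. A donor-only, electron-rich aryldiazomethane such as A4 is unstable and lacks the acceptor group on which the selectivity of such catalysts depends. This ring expansion is not established for benzodioxoles. Bromide-to-allyl coupling and desilylation still follow.
- Comparison: the chosen plan is longer by one or two steps but rests on reaction types of known stereochemical course.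

**Alternative 3:** The cut is the alkyl O4–C3 bond together with a C–H bond of the methyl group. A cobalt hydride generated from a Co(salen) complex, a silane and an oxidant would transfer a hydrogen atom to the vinyl CH2 of phenol A6. The C4a phenol oxygen would then capture C3 to close ring B and give A7.
- Merits: the conditions are mild and nearly neutral, and the methyl group is created from a vinyl group. The C2 centre of A6 could come from a catalytic asymmetric allylic etherification, so either enantiomer is equally accessible. That is an advantage over a chiral-pool route, although the chosen plan can answer it with ethyl (R)-lactate.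
- Weak points: the radical or cation at C3 is β to the aryloxy oxygen O1 and next to the doubly activated C2–H. Loss of the aryloxy group or a hydride shift would therefore destroy C2. The trans selectivity of a kinetically controlled closure is uncertain. A6 needs a catechol alkylated at O1 only, which is exactly the differentiation that eugenol provides for free. The bromide must still be exchanged for allyl, and the methoxymethyl group removed with acid.
- Comparison: the chosen plan fixes both centres in an open chain before ring closure and closes the ring at an aryl carbon, where no stereocentre is at risk.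

Key step: step 6

## Route

Step 1
Reactants: 1 eugenol (4-allyl-2-methoxyphenol); 2 ethyl (S)-lactate
Product: 3 ethyl (R)-2-(4-allyl-2-methoxyphenoxy)propanoate
Conditions: PPh3, DIAD, THF, 0 °C to rt
Reagents that add atoms: none
Why: Mitsunobu etherification; the phenol displaces the activated secondary hydroxyl of the lactate by SN2 with inversion, so the (S) ester gives the (R) aryl ether, the future C3.

Step 2
Reactants: 3 ethyl (R)-2-(4-allyl-2-methoxyphenoxy)propanoate
Product: 4 ethyl (R)-2-(4-allyl-5-bromo-2-methoxyphenoxy)propanoate
Conditions: NBS (1.05 equiv), MeCN, 0 °C to rt, dark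
Reagents that add atoms: N-bromosuccinimide, O=C1CCC(=O)N1Br
Why: Electrophilic aromatic bromination; the only free position para to an alkoxy group is the one para to methoxyl and ortho to allyl, the usual site in 4-allyl-1,2-dialkoxybenzenes, and polar radical-free conditions should favour the activated ring over the terminal alkene and the allylic CH2.

Step 3
Reactants: 4 ethyl (R)-2-(4-allyl-5-bromo-2-methoxyphenoxy)propanoate
Product: 5 (R)-2-(4-allyl-5-bromo-2-methoxyphenoxy)propanal
Conditions: i-Bu2AlH (1.1 equiv), CH2Cl2, −78 °C; MeOH, then aq potassium sodium tartrate; used at once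
Reagents that add atoms: none
Why: Partial reduction of an ester with i-Bu2AlH; the α-aryloxy oxygen stabilises the aluminium hemiacetal at −78 °C so that the aldehyde is released only on work-up, and the crude aldehyde is used at once to protect the epimerisable α-centre.

Step 4
Reactants: 6 4-bromo-2,6-dimethoxyphenol
Product: 7 (4-bromo-2,6-dimethoxyphenoxy)triisopropylsilane
Conditions: TIPSCl, imidazole, DMF, 40 °C
Reagents that add atoms: chlorotriisopropylsilane, CC(C)[Si](Cl)(C(C)C)C(C)C
Why: Silylation of a phenol with a silyl chloride and imidazole; the triisopropylsilyl ether is chosen because it resists alkoxides and amide bases better than smaller silyl ethers.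

Step 5
Reactants: 5 (R)-2-(4-allyl-5-bromo-2-methoxyphenoxy)propanal; 7 (4-bromo-2,6-dimethoxyphenoxy)triisopropylsilane
Product: 9 (1R,2R)-2-(4-allyl-5-bromo-2-methoxyphenoxy)-1-[3,5-dimethoxy-4-(triisopropylsilyloxy)phenyl]propan-1-ol, via arylmagnesium bromide 8 (not isolated)
Conditions: 7, Mg, THF, 50 °C; then 5, MgBr2·OEt2, CH2Cl2, −78 °C; aq NH4Cl
Reagents that add atoms: none
Why: Grignard addition under Cram chelate control; magnesium is held between the carbonyl oxygen and the bidentate 2-methoxyphenoxy group, and the aryl nucleophile attacks the chelate face that carries H and not CH3, which should give the threo (1R,2R) alcohol. The aryl bromide of 5 is inert to an arylmagnesium bromide at −78 °C.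

Step 6
Reactants: 9 (1R,2R)-2-(4-allyl-5-bromo-2-methoxyphenoxy)-1-[3,5-dimethoxy-4-(triisopropylsilyloxy)phenyl]propan-1-ol
Product: 12 (2R,3R)-7-allyl-5-methoxy-3-methyl-2-[3,5-dimethoxy-4-(triisopropylsilyloxy)phenyl]-2,3-dihydro-1,4-benzodioxine, via aryne lithium alkoxide 10 (not isolated), via 8-lithiobenzodioxine 11 (not isolated)
Conditions: lithium 2,2,6,6-tetramethylpiperidide (3 equiv, from 2,2,6,6-tetramethylpiperidine and n-BuLi), THF, −78 °C, then to −20 °C; aq NH4Cl
Reagents that add atoms: none
Why: Benzyne cyclisation, the intramolecular capture of an aryne by a tethered alkoxide after generation from a meta-haloaryl ether with a lithium amide. The first equivalent of amide deprotonates the alcohol; the second, guided by the neighbouring lithium alkoxide, removes C8a–H, the only ring hydrogen flanked by oxygen and bromine, and loss of LiBr on warming gives aryne 10 between C8 and C8a. The alkoxide O1 adds in the plane of the aryne to C8a, a 6-exo-dig-type closure of ring B in which the reacting in-plane π bond stays outside the new ring, and the resulting aryllithium 11 is protonated by the amine or on work-up. No stereocentre is created and no bond to C2 or C3 is broken, so (1R,2R) in 9 becomes (2R,3R) in 12 with retention at both centres. Regiochemically, the aryne can form only on the C8a side of bromine because C7 carries the allyl group. An external nucleophile would prefer C8, distal to O4, but the four-atom tether reaches only C8a, since attack at C8 would require a meta-bridged ring. Chemoselectivity rests on the hindered amide, which should not add to the aryne, on abstraction of the activated aryl hydrogen at −78 °C being faster than that of the allylic CH2, and on the bulky silyl ether resisting the alkoxide.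

Step 7
Reactants: 12 (2R,3R)-7-allyl-5-methoxy-3-methyl-2-[3,5-dimethoxy-4-(triisopropylsilyloxy)phenyl]-2,3-dihydro-1,4-benzodioxine
Product: 13 4-[(2R,3R)-7-allyl-5-methoxy-3-methyl-2,3-dihydro-1,4-benzodioxin-2-yl]-2,6-dimethoxyphenol (target)
Conditions: Bu4NF, AcOH, THF, 0 °C
Reagents that add atoms: none
Why: Fluoride-induced cleavage of an aryl silyl ether; acetic acid buffers the phenoxide so that the para-hydroxybenzyl ether at C2 is not exposed to strong base, and allyl group, methyl ethers and both stereocentres are untouched.

## Compound list

1 | eugenol (4-allyl-2-methoxyphenol) | C=CCc1ccc(O)c(OC)c1 | starting material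
2 | ethyl (S)-lactate | CCOC(=O)[C@H](C)O | starting material
3 | ethyl (R)-2-(4-allyl-2-methoxyphenoxy)propanoate | C=CCc1ccc(O[C@H](C)C(=O)OCC)c(OC)c1 | intermediate
4 | ethyl (R)-2-(4-allyl-5-bromo-2-methoxyphenoxy)propanoate | C=CCc1cc(OC)c(O[C@H](C)C(=O)OCC)cc1Br | intermediate
5 | (R)-2-(4-allyl-5-bromo-2-methoxyphenoxy)propanal | C=CCc1cc(OC)c(O[C@H](C)C=O)cc1Br | intermediate
6 | 4-bromo-2,6-dimethoxyphenol | COc1cc(Br)cc(OC)c1O | starting material
7 | (4-bromo-2,6-dimethoxyphenoxy)triisopropylsilane | COc1cc(Br)cc(OC)c1O[Si](C(C)C)(C(C)C)C(C)C | intermediate
8 | [3,5-dimethoxy-4-(triisopropylsilyloxy)phenyl]magnesium bromide | COc1cc([Mg]Br)cc(OC)c1O[Si](C(C)C)(C(C)C)C(C)C | intermediate (not isolated)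
9 | (1R,2R)-2-(4-allyl-5-bromo-2-methoxyphenoxy)-1-[3,5-dimethoxy-4-(triisopropylsilyloxy)phenyl]propan-1-ol | C=CCc1cc(OC)c(O[C@H](C)[C@H](O)c2cc(OC)c(O[Si](C(C)C)(C(C)C)C(C)C)c(OC)c2)cc1Br | intermediate
10 | lithium (1R,2R)-2-(4-allyl-2-methoxy-5,6-didehydrophenoxy)-1-[3,5-dimethoxy-4-(triisopropylsilyloxy)phenyl]propan-1-olate (aryne between C8 and C8a) | C=CCC1=CC(OC)=C(O[C@H](C)[C@H]([O-])c2cc(OC)c(O[Si](C(C)C)(C(C)C)C(C)C)c(OC)c2)C#C1.[Li+] | intermediate (not isolated)
11 | (2R,3R)-7-allyl-8-lithio-5-methoxy-3-methyl-2-[3,5-dimethoxy-4-(triisopropylsilyloxy)phenyl]-2,3-dihydro-1,4-benzodioxine | C=CCc1cc(OC)c2c(c1[Li])O[C@H](c1cc(OC)c(O[Si](C(C)C)(C(C)C)C(C)C)c(OC)c1)[C@@H](C)O2 | intermediate (not isolated)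
12 | (2R,3R)-7-allyl-5-methoxy-3-methyl-2-[3,5-dimethoxy-4-(triisopropylsilyloxy)phenyl]-2,3-dihydro-1,4-benzodioxine | C=CCc1cc(OC)c2c(c1)O[C@H](c1cc(OC)c(O[Si](C(C)C)(C(C)C)C(C)C)c(OC)c1)[C@@H](C)O2 | intermediate
13 | 4-[(2R,3R)-7-allyl-5-methoxy-3-methyl-2,3-dihydro-1,4-benzodioxin-2-yl]-2,6-dimethoxyphenol | C=CCc1cc(OC)c2c(c1)O[C@H](c1cc(OC)c(O)c(OC)c1)[C@@H](C)O2 | target

## Step count and risks

Total: 7 steps. Longest linear sequence: 6 steps (1 → 3 → 4 → 5 → 9 → 12 → 13; the one-step preparation of 7 joins at step 5).

**Step 6 (key step).** Three processes are most likely to interfere: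
- migration of the allyl double bond into conjugation through deprotonation of the allylic CH2 by excess amide or by aryllithium 11;
- intermolecular capture of the aryne by amide or by a second alkoxide in place of ring closure;
- sluggish loss of LiBr, so that warming is needed and the first two processes gain ground.

Fallback: the same C8a–O1 bond is made by palladium-catalysed intramolecular aryl etherification, with the bromine placed on C8a. Setting out from 1, ortho-bromination of the free phenol (NBS, catalytic i-Pr2NH, CH2Cl2) gives 4-allyl-2-bromo-6-methoxyphenol F1. Mitsunobu reaction with 2 gives ethyl (R)-2-(4-allyl-2-bromo-6-methoxyphenoxy)propanoate F2, and i-Bu2AlH reduces it to (R)-2-(4-allyl-2-bromo-6-methoxyphenoxy)propanal F3. Chelation-controlled addition of 8 gives (1R,2R)-2-(4-allyl-2-bromo-6-methoxyphenoxy)-1-[3,5-dimethoxy-4-(triisopropylsilyloxy)phenyl]propan-1-ol F4. Ring closure with Pd(OAc)2, 2-(di-tert-butylphosphino)-1,1'-binaphthyl and Cs2CO3 in toluene at 70 °C returns to the route at 12.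

**Step 5.** The likely failure is poor facial selectivity, because an aryl ether oxygen is a weak donor and the Felkin–Anh mode leads to the erythro alcohol. Base-induced epimerisation of the α-aryloxy aldehyde before addition is the second concern. Fallback: the C2 centre is set by hydride instead of by the carbon nucleophile. Setting out from 4, MeNH(OMe)·HCl and i-PrMgCl give (R)-2-(4-allyl-5-bromo-2-methoxyphenoxy)-N-methoxy-N-methylpropanamide F5. Acylation of 8 gives (R)-2-(4-allyl-5-bromo-2-methoxyphenoxy)-1-[3,5-dimethoxy-4-(triisopropylsilyloxy)phenyl]propan-1-one F6. Reduction with the bulky, non-chelating LiBH(s-Bu)3 in THF at −78 °C should follow the Felkin–Anh mode, which for the ketone leads to the threo alcohol, and the route is rejoined at 9.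

**Step 2.** The likely failure is competing addition of bromine to the terminal alkene, or radical bromination of the allylic CH2. Fallback: the alkene is deliberately protected as its dibromide. Setting out from 3, Br2 (2 equiv) in CH2Cl2 gives ethyl (2R)-2-[5-bromo-4-(2,3-dibromopropyl)-2-methoxyphenoxy]propanoate F7. Zinc in AcOH/EtOH then removes the vicinal bromines only and returns to the route at 4.

**Step 3.** The likely failures are over-reduction to the primary alcohol and epimerisation of the aldehyde during work-up. Fallback: setting out from 4, full reduction with LiBH4 in THF gives (R)-2-(4-allyl-5-bromo-2-methoxyphenoxy)propan-1-ol F8, a stable compound that can be purified. Oxidation with Dess–Martin periodinane buffered with NaHCO3 immediately before use returns to the route at 5.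

## Further compounds

F1 | step 6 | 4-allyl-2-bromo-6-methoxyphenol | C=CCc1cc(Br)c(O)c(OC)c1
F2 | step 6 | ethyl (R)-2-(4-allyl-2-bromo-6-methoxyphenoxy)propanoate | C=CCc1cc(Br)c(O[C@H](C)C(=O)OCC)c(OC)c1
F3 | step 6 | (R)-2-(4-allyl-2-bromo-6-methoxyphenoxy)propanal | C=CCc1cc(Br)c(O[C@H](C)C=O)c(OC)c1
F4 | step 6 | (1R,2R)-2-(4-allyl-2-bromo-6-methoxyphenoxy)-1-[3,5-dimethoxy-4-(triisopropylsilyloxy)phenyl]propan-1-ol | C=CCc1cc(Br)c(O[C@H](C)[C@H](O)c2cc(OC)c(O[Si](C(C)C)(C(C)C)C(C)C)c(OC)c2)c(OC)c1
F5 | step 5 | (R)-2-(4-allyl-5-bromo-2-methoxyphenoxy)-N-methoxy-N-methylpropanamide | C=CCc1cc(OC)c(O[C@H](C)C(=O)N(C)OC)cc1Br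
F6 | step 5 | (R)-2-(4-allyl-5-bromo-2-methoxyphenoxy)-1-[3,5-dimethoxy-4-(triisopropylsilyloxy)phenyl]propan-1-one | C=CCc1cc(OC)c(O[C@H](C)C(=O)c2cc(OC)c(O[Si](C(C)C)(C(C)C)C(C)C)c(OC)c2)cc1Br
F7 | step 2 | ethyl (2R)-2-[5-bromo-4-(2,3-dibromopropyl)-2-methoxyphenoxy]propanoate (both epimers at the CHBr carbon) | BrCC(Br)Cc1cc(OC)c(O[C@H](C)C(=O)OCC)cc1Br
F8 | step 3 | (R)-2-(4-allyl-5-bromo-2-methoxyphenoxy)propan-1-ol | C=CCc1cc(OC)c(O[C@H](C)CO)cc1Br
A1 | alternative 1 | methyl 4-bromo-3-{(1R,2R)-1-[3,5-dimethoxy-4-(methoxymethoxy)phenyl]-2-hydroxypropoxy}-5-methoxybenzoate | COC(=O)c1cc(OC)c(Br)c(c1)O[C@H](c1cc(OC)c(OCOC)c(OC)c1)[C@@H](C)O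
A2 | alternative 1 | methyl (2R,3R)-5-methoxy-3-methyl-2-[3,5-dimethoxy-4-(methoxymethoxy)phenyl]-2,3-dihydro-1,4-benzodioxine-7-carboxylate | COC(=O)c1cc(OC)c2c(c1)O[C@H](c1cc(OC)c(OCOC)c(OC)c1)[C@@H](C)O2
A3 | alternative 2 | 6-bromo-4-methoxy-2-methyl-1,3-benzodioxole (racemic acetal) | CC1Oc2cc(Br)cc(OC)c2O1
A4 | alternative 2 | tert-butyl[4-(diazomethyl)-2,6-dimethoxyphenoxy]dimethylsilane | COc1cc(C=[N+]=[N-])cc(OC)c1O[Si](C)(C)C(C)(C)C
A5 | alternative 2 | (2R,3R)-7-bromo-2-[4-(tert-butyldimethylsilyloxy)-3,5-dimethoxyphenyl]-5-methoxy-3-methyl-2,3-dihydro-1,4-benzodioxine | Brc1cc(OC)c2c(c1)O[C@H](c1cc(OC)c(O[Si](C)(C)C(C)(C)C)c(OC)c1)[C@@H](C)O2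
A6 | alternative 3 | 4-bromo-2-{(1S)-1-[3,5-dimethoxy-4-(methoxymethoxy)phenyl]prop-2-en-1-yloxy}-6-methoxyphenol | Brc1cc(OC)c(O)c(c1)O[C@H](c1cc(OC)c(OCOC)c(OC)c1)C=C
A7 | alternative 3 | (2R,3R)-7-bromo-5-methoxy-3-methyl-2-[3,5-dimethoxy-4-(methoxymethoxy)phenyl]-2,3-dihydro-1,4-benzodioxine | Brc1cc(OC)c2c(c1)O[C@H](c1cc(OC)c(OCOC)c(OC)c1)[C@@H](C)O2
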